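**Assumption:** eremophilane numbering is used for all bicyclic compounds (ring A = C1–C5, C10; ring B = C5–C10; C3 carries O, C4 and C5 carry CH3, C8 is the ring-B carbonyl, C11 is the side-chain carbon on C7); β = face of the C5 methyl, α = opposite face; in this numbering the target is 3R,4R,5R (3α-acyloxy, 4β-CH3, 5β-CH3) with a Z acrylate.

## Retrosynthetic overview

1. Ester C–O bond last: target ⇒ 3α,11-dihydroxy-6,9-dien-8-one + (Z)-2-methyl-3-(methylsulfanyl)acrylic acid (from propargyl alcohol by anti-carbomagnesiation/iodination, oxidation, C–S coupling).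
2. C11–OH and C6=C7 ⇒ Schenck ene reaction of the 7(11),9-dien-8-one; its C7–C11 bond ⇒ intermolecular zinc-enolate aldol of the 9-en-8-one with acetone, then dehydration.
3. 3α-OH/4β-CH3 ⇒ hydroboration of a 4-methyl-Δ3 alkene, made from the C4 ketone via its enol triflate while the enone is masked as a dithiolane.
4. Bicycle ⇒ (S)-Wieland–Miescher ketone. Ring A is bought (2-methylcyclohexane-1,3-dione); ring B is formed second, by the key intermolecular Michael addition to methyl vinyl ketone (C5–C6 bond, quaternary carbon) and L-proline-catalysed intramolecular aldol condensation (sets C5).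

## Route

Step 1
Reactants: 1 2-methylcyclohexane-1,3-dione; 2 methyl vinyl ketone
Product: 3 2-methyl-2-(3-oxobutyl)cyclohexane-1,3-dione
Conditions: H2O, AcOH (cat.), hydroquinone (cat.), 75 °C, 1 h
Reagents that add atoms: none
Why: Intermolecular Michael addition of the stabilised dione enol to the enone forms the C5–C6 bond and the (still prochiral) quaternary carbon; the product has no acidic C–H left at that carbon, so it neither reverts nor over-alkylates.

Step 2
Reactants: 3 2-methyl-2-(3-oxobutyl)cyclohexane-1,3-dione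
Product: 5 (S)-Wieland–Miescher ketone, via cis-fused ketol 4 (not isolated)
Conditions: L-proline (5 mol %), DMSO, rt, 5 d; recrystallise (Et2O, −20 °C) to >99% ee
Reagents that add atoms: none
Why: Hajos–Parrish–Eder–Sauer–Wiechert reaction: the L-proline enamine of the side-chain ketone attacks one of the two enantiotopic ring carbonyls through a carboxylic-acid-organised chair transition state, which sets C5 (S in the diketone), and the ketol then dehydrates.

Step 3
Reactants: 5 (S)-Wieland–Miescher ketone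
Product: 6 C8 1,3-dithiolane of 5 (C4 ketone free, C9=C10 retained, 5S)
Conditions: HSCH2CH2SH (1.05 equiv), TsOH·H2O (cat.), AcOH, rt
Reagents that add atoms: ethane-1,2-dithiol, SCCS
Why: Chemoselective thioketalisation: in acetic acid the enone carbonyl reacts faster than the neopentyl saturated ketone (as in steroid 4-ene-3,17-diones), and the alkene does not migrate.

Step 4
Reactants: 6 C8 1,3-dithiolane of 5
Product: 8 C3=C4 enol triflate (5S), via potassium enolate 7 (not isolated)
Conditions: KHMDS, THF, −78 °C; then PhNTf2, −78 → 0 °C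
Reagents that add atoms: N-phenylbis(trifluoromethanesulfonimide), O=S(=O)(N(c1ccccc1)S(=O)(=O)C(F)(F)F)C(F)(F)F
Why: Enolisation can only go toward C3 because C5 is quaternary, and O-sulfonylation of the enolate gives a single enol triflate.

Step 5
Reactants: 8 C3=C4 enol triflate
Product: 9 4-methyl-3,9-diene C8-dithiolane (5R)
Conditions: Me2CuLi (from MeLi/CuI), THF–Et2O, −20 → 0 °C
Reagents that add atoms: lithium dimethylcuprate, [Li+].C[Cu-]C (made in the flask from methyllithium, [Li]C, and CuI)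
Why: McMurry–Scott cuprate/vinyl triflate cross-coupling replaces OTf by CH3 with the alkene fixed at C3=C4; the dithiolane is inert to cuprates.

Step 6
Reactants: 9 4-methyl-3,9-diene C8-dithiolane
Product: 11 3α-hydroxy-4β-methyl dithiolane (3R,4R,5R), via C3 alkylborane 10 (not isolated)
Conditions: BH3·THF (1.5 equiv), THF, 0 °C → rt; then 3 M NaOH, 30% H2O2, 0 °C, 30 min
Reagents that add atoms: hydrogen peroxide, OO
Why: Brown hydroboration–oxidation: syn, anti-Markovnikov addition of H–B to C3=C4 from the α-face, opposite the axial C5 methyl, sets 3α-OH and 4β-CH3 together, while the C9=C10 alkene, flanked by the dithiolane and the quaternary carbon, reacts much more slowly.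

Step 7
Reactants: 11 3α-hydroxy-4β-methyl dithiolane
Product: 12 3α-TBS ether of 11
Conditions: TBSOTf, 2,6-lutidine, CH2Cl2, 0 °C
Reagents that add atoms: tert-butyldimethylsilyl trifluoromethanesulfonate, CC(C)(C)[Si](C)(C)OS(=O)(=O)C(F)(F)F
Why: Standard silylation of the equatorial secondary alcohol, protecting it through the enolate, sulfonylation and photooxygenation steps.

Step 8
Reactants: 12 3α-TBS ether of 11
Product: 13 (3R,4R,5R)-3-(TBSO)-4,5-dimethyl-9-en-8-one
Conditions: PhI(OCOCF3)2 (1.5 equiv), MeCN–H2O (9:1), 0 °C, 15 min; aq. NaHCO3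
Reagents that add atoms: water, O
Why: Stork–Zhao oxidative dethioketalisation: S-activation by iodine(III) and hydrolysis of the allylic thionium ion return the enone within minutes, before the TBS ether is affected.

Step 9
Reactants: 13 (3R,4R,5R)-3-(TBSO)-4,5-dimethyl-9-en-8-one; 14 acetone
Product: 17 C7 acetone aldol adduct (3R,4R,5R,7S major), via lithium dienolate 15 (not isolated), via chlorozinc dienolate 16 (not isolated)
Conditions: LDA (1.15 equiv), THF, −78 °C; ZnCl2 (1.2 equiv), −78 → −40 °C; acetone (5 equiv), −40 °C; aq. NH4Cl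
Reagents that add atoms: none
Why: Directed intermolecular aldol: kinetic α′-deprotonation gives the cross-conjugated C7 enolate, and the zinc enolate adds to acetone without proton transfer or retro-aldol; the C7 centre (substituent equatorial, trans to the C5 methyl) is removed in step 10.

Step 10
Reactants: 17 C7 acetone aldol adduct
Product: 19 O-TBS isopetasol (3-(TBSO)-eremophila-7(11),9-dien-8-one), via tertiary mesylate 18 (not isolated)
Conditions: MsCl, Et3N, DMAP (cat.), CH2Cl2, 0 °C → rt; then DBU, rt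
Reagents that add atoms: none
Why: Sulfonylation of the tertiary aldol and E1cB elimination through the C7 enolate give the conjugated isopropylidene; DBU converts any isopropenyl isomer into this thermodynamic cross-conjugated dienone.

Step 11
Reactants: 19 O-TBS isopetasol
Product: 21 3-(TBSO)-11-hydroxyeremophila-6,9-dien-8-one, via C11 hydroperoxide 20 (not isolated)
Conditions: O2, TPP (cat.), hν (Na lamp), CH2Cl2, 0 °C; then PPh3, 0 °C → rt
Reagents that add atoms: dioxygen, O=O
Why: Schenck ene reaction of the s-cis enone with singlet oxygen: by the gem effect the allylic hydrogen is taken from C6 (the carbon geminal to the carbonyl), oxygen is delivered to C11 and the alkene shifts to C6=C7; PPh3 reduces the hydroperoxide, and the s-trans C9=C10 enone is inert.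

Step 12
Reactants: 21 3-(TBSO)-11-hydroxyeremophila-6,9-dien-8-one
Product: 22 (3R,4R,5R)-3,11-dihydroxyeremophila-6,9-dien-8-one
Conditions: HF·pyridine, THF–pyridine, 0 °C → rt
Reagents that add atoms: none
Why: Fluoride-driven desilylation under buffered, non-basic conditions that leave the dienone and the tertiary alcohol untouched.

Step 13
Reactants: 23 prop-2-yn-1-ol
Product: 25 (Z)-3-iodo-2-methylprop-2-en-1-ol, via cyclic alkenylmagnesium alkoxide 24 (not isolated)
Conditions: MeMgBr (3 equiv), CuI (10 mol %), THF, −10 °C → rt; then I2, −40 → 0 °C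
Reagents that add atoms: methylmagnesium bromide, C[Mg]Br; iodine, II
Why: Copper-catalysed anti-carbomagnesiation of the propargylic alkoxide (Duboudin reaction) puts CH3 on C2 and magnesium on C3 cis to CH2O in a five-membered chelate; iodinolysis with retention fixes the Z geometry.

Step 14
Reactants: 25 (Z)-3-iodo-2-methylprop-2-en-1-ol
Product: 27 (Z)-3-iodo-2-methylprop-2-enoic acid, via (Z)-iodo enal 26 (not isolated)
Conditions: CrO3, H2SO4, acetone–H2O (Jones), 0 °C
Reagents that add atoms: water, O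
Why: Jones oxidation takes the allylic alcohol through the aldehyde hydrate to the acid at 0 °C, without touching the vinyl iodide or its geometry.

Step 15
Reactants: 27 (Z)-3-iodo-2-methylprop-2-enoic acid
Product: 28 (Z)-2-methyl-3-(methylsulfanyl)prop-2-enoic acid
Conditions: NaSMe (2.2 equiv), CuI (10 mol %), DMF, 0 → 40 °C; then 1 M HCl
Reagents that add atoms: sodium methanethiolate, [Na+].[S-]C
Why: Carboxylate-assisted Ullmann-type C–S coupling (equivalently addition–elimination at the β-carbon) replaces iodide with retention, so sulfur stays cis to the carboxyl group.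

Step 16
Reactants: 22 (3R,4R,5R)-3,11-dihydroxyeremophila-6,9-dien-8-one; 28 (Z)-2-methyl-3-(methylsulfanyl)prop-2-enoic acid
Product: 30 target ester CNP0150028.1, via Yamaguchi mixed anhydride 29 (not isolated)
Conditions: 2,4,6-Cl3C6H2COCl, Et3N, THF, 0 °C; then 22, DMAP, toluene, 0 °C → rt
Reagents that add atoms: none
Why: Yamaguchi esterification acylates the secondary C3 alcohol only (the tertiary C11 alcohol is unreactive at rt); no stereocentre is touched and the low temperature limits Z/E scrambling.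

## Compound list

1 | 2-methylcyclohexane-1,3-dione | CC1C(=O)CCCC1=O | starting material
2 | methyl vinyl ketone (but-3-en-2-one) | CC(=O)C=C | starting material
3 | 2-methyl-2-(3-oxobutyl)cyclohexane-1,3-dione | CC(=O)CCC1(C)C(=O)CCCC1=O | intermediate
4 | (4aS,8aS)-4a-hydroxy-8a-methyloctahydronaphthalene-1,6-dione (cis-fused ketol, OH cis to CH3) | C1CC[C@]2(O)CC(=O)CC[C@]2(C)C1=O | intermediate
5 | (S)-Wieland–Miescher ketone, (8aS)-8a-methyl-3,4,8,8a-tetrahydronaphthalene-1,6(2H,7H)-dione | C[C@]12CCC(=O)C=C1CCCC2=O | intermediate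
6 | (5S)-C8 spiro-1,3-dithiolane of 5; C4 ketone free, C9=C10 alkene | C[C@]12CCC3(SCCS3)C=C1CCCC2=O | intermediate
7 | potassium C3=C4 enolate of 6 (5S) | C[C@]12CCC3(SCCS3)C=C1CCC=C2[O-].[K+] | intermediate
8 | (5S)-C4 enol triflate (C3=C4), C8 dithiolane, C9=C10 alkene | C[C@]12CCC3(SCCS3)C=C1CCC=C2OS(=O)(=O)C(F)(F)F | intermediate
9 | (5R)-4,5-dimethyl-3,9-diene with C8 dithiolane | C[C@]12CCC3(SCCS3)C=C1CCC=C2C | intermediate
10 | (3R,4S,5R)-3α-boryl-4β,5β-dimethyl-9-ene C8 dithiolane (alkylborane, drawn as RBH2) | B[C@@H]1CCC2=CC3(SCCS3)CC[C@]2(C)[C@H]1C | intermediate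
11 | (3R,4R,5R)-3α-hydroxy-4β,5β-dimethyl-9-ene C8 dithiolane | O[C@@H]1CCC2=CC3(SCCS3)CC[C@]2(C)[C@H]1C | intermediate
12 | (3R,4R,5R)-3α-(tert-butyldimethylsilyloxy)-4β,5β-dimethyl-9-ene C8 dithiolane | CC(C)(C)[Si](C)(C)O[C@@H]1CCC2=CC3(SCCS3)CC[C@]2(C)[C@H]1C | intermediate
13 | (4aR,5R,6R)-6-(tert-butyldimethylsilyloxy)-4a,5-dimethyl-4,4a,5,6,7,8-hexahydronaphthalen-2(3H)-one (3α-OTBS-9-en-8-one) | CC(C)(C)[Si](C)(C)O[C@@H]1CCC2=CC(=O)CC[C@]2(C)[C@H]1C | intermediate
14 | acetone | CC(C)=O | starting material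
15 | lithium 7,9-dien-8-olate of 13 | CC(C)(C)[Si](C)(C)O[C@@H]1CCC2=CC([O-])=CC[C@]2(C)[C@H]1C.[Li+] | intermediate
16 | chlorozinc 7,9-dien-8-olate of 13 | CC(C)(C)[Si](C)(C)O[C@@H]1CCC2=CC(O[Zn]Cl)=CC[C@]2(C)[C@H]1C | intermediate
17 | (3R,4R,5R,7S)-3-(TBSO)-7-(2-hydroxypropan-2-yl)-4,5-dimethyl-9-en-8-one (C7 substituent α) | CC(C)(C)[Si](C)(C)O[C@@H]1CCC2=CC(=O)[C@H](C(C)(C)O)C[C@]2(C)[C@H]1C | intermediate
18 | tertiary methanesulfonate of 17 | CC(C)(C)[Si](C)(C)O[C@@H]1CCC2=CC(=O)[C@H](C(C)(C)OS(C)(=O)=O)C[C@]2(C)[C@H]1C | intermediate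
19 | (3R,4R,5R)-3-(TBSO)-eremophila-7(11),9-dien-8-one (O-TBS isopetasol; 7-isopropylidene) | CC(C)(C)[Si](C)(C)O[C@@H]1CCC2=CC(=O)C(=C(C)C)C[C@]2(C)[C@H]1C | intermediate
20 | (3R,4R,5R)-3-(TBSO)-11-hydroperoxyeremophila-6,9-dien-8-one | CC(C)(C)[Si](C)(C)O[C@@H]1CCC2=CC(=O)C(C(C)(C)OO)=C[C@]2(C)[C@H]1C | intermediate
21 | (3R,4R,5R)-3-(TBSO)-11-hydroxyeremophila-6,9-dien-8-one | CC(C)(C)[Si](C)(C)O[C@@H]1CCC2=CC(=O)C(C(C)(C)O)=C[C@]2(C)[C@H]1C | intermediate
22 | (4aR,5R,6R)-6-hydroxy-3-(2-hydroxypropan-2-yl)-4a,5-dimethyl-5,6,7,8-tetrahydronaphthalen-2(4aH)-one (3α,11-diol) | O[C@@H]1CCC2=CC(=O)C(C(C)(C)O)=C[C@]2(C)[C@H]1C | intermediate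
23 | prop-2-yn-1-ol (propargyl alcohol) | C#CCO | starting material
24 | 4-methyl-2,5-dihydro-1,2-oxamagnesole (cyclic (Z)-alkenylmagnesium alkoxide) | CC1=C[Mg]OC1 | intermediate
25 | (Z)-3-iodo-2-methylprop-2-en-1-ol | I/C=C(/C)CO | intermediate
26 | (Z)-3-iodo-2-methylprop-2-enal | I/C=C(/C)C=O | intermediate
27 | (Z)-3-iodo-2-methylprop-2-enoic acid | I/C=C(/C)C(=O)O | intermediate
28 | (Z)-2-methyl-3-(methylsulfanyl)prop-2-enoic acid | CS/C=C(/C)C(=O)O | intermediate
29 | (Z)-2-methyl-3-(methylsulfanyl)prop-2-enoic 2,4,6-trichlorobenzoic anhydride | CS/C=C(/C)C(=O)OC(=O)c1c(Cl)cc(Cl)cc1Cl | intermediate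
30 | (1R,2R,8aR)-7-(2-hydroxypropan-2-yl)-1,8a-dimethyl-6-oxo-1,2,3,4,6,8a-hexahydronaphthalen-2-yl (Z)-2-methyl-3-(methylsulfanyl)prop-2-enoate (CNP0150028.1) | CS/C=C(/C)C(=O)O[C@@H]1CCC2=CC(=O)C(C(C)(C)O)=C[C@]2(C)[C@H]1C | target

## Step count and risks

Total steps: 16. Longest linear sequence: 13 (steps 1–12 and 16); the acid 28 is made in a 3-step side branch (steps 13–15).

**Step 6 (hydroboration next to a dithiolane; face and alkene selectivity).** The fallback sets out from 5 and comes back at 13, and avoids sulfur altogether. NaBH4 (0.3 equiv, EtOH, −10 °C) reduces only the saturated C4 ketone to the 4β-hydroxy enone F1. Ethylene glycol/TsOH (benzene, Dean–Stark) masks the enone as the dioxolane with the alkene moved to C1=C10, giving the hydroxy ketal F2. Dess–Martin periodinane returns the C4 ketone as the ketal ketone F3. LDA/TMSCl gives the C3=C4 silyl enol ether F4. Rubottom oxidation (mCPBA, NaHCO3, CH2Cl2, −20 °C; dilute citric acid) from the face opposite the C5 methyl gives the 3α-hydroxy-4-ketone F5. Wittig methylenation (Ph3P=CH2, 3 equiv, THF, reflux) gives the 4-methylene-3α-ol F6. H2/RhCl(PPh3)3 reduces only the exocyclic alkene, from the α-face, to the 4β-methyl-3α-ol ketal F7. 1 M HCl/THF removes the dioxolane and returns the alkene to conjugation, giving the 3α-hydroxy enone F8, and TBSOTf/2,6-lutidine then gives 13.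

**Step 11 (regioselectivity of the ene reaction: C6–H versus the methyl hydrogens).** The fallback sets out from 17 and comes back at 21, bypassing steps 10 and 11. TMS-imidazole caps the tertiary alcohol as the tertiary TMS ether F9. LDA then TMSCl (THF, −78 °C) gives the C7=C8 silyl dienol ether F10. Saegusa–Ito oxidation (Pd(OAc)2, MeCN, rt) introduces C6=C7 directly (the only β-hydrogens are on C6) and gives the dienone TMS ether F11. K2CO3/MeOH cleaves only the tertiary TMS ether and gives 21.

**Step 16 (Z→E isomerisation of the β-thioacrylate by DMAP addition–elimination, or sluggish acylation).** The fallback sets out from 22 and 27 and comes back at 30. Acid 27 is converted with 1-chloro-N,N,2-trimethylprop-1-en-1-amine (CH2Cl2, 0 °C) into (Z)-3-iodo-2-methylprop-2-enoyl chloride F12. This acylates only the secondary alcohol of 22 (2,6-lutidine, CH2Cl2, −20 °C, no nucleophilic catalyst) to give the C3 (Z)-iodoacrylate F13. NaSMe (1.0 equiv, THF, −40 °C) then displaces iodide by stereoretentive addition–elimination, which should outrun reversible thiolate addition to the hindered dienone, and gives 30.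

## Further compounds

F1 | step 6 | (4aS,5S)-5-hydroxy-4a-methyl-4,4a,5,6,7,8-hexahydronaphthalen-2(3H)-one (4β-hydroxy enone) | C[C@]12CCC(=O)C=C1CCC[C@@H]2O
F2 | step 6 | C8 ethylene ketal of F1 with the alkene at C1=C10 (4β-OH, 5β-CH3) | C[C@]12CCC3(OCCO3)CC1=CCC[C@@H]2O
F3 | step 6 | (5S)-C4 ketone with C8 dioxolane and C1=C10 alkene | C[C@]12CCC3(OCCO3)CC1=CCCC2=O
F4 | step 6 | C3=C4 trimethylsilyl enol ether of F3 | C[C@]12CCC3(OCCO3)CC1=CCC=C2O[Si](C)(C)C
F5 | step 6 | 3α-hydroxy-4-ketone with C8 dioxolane and C1=C10 alkene (3R) | O[C@@H]1CC=C2CC3(OCCO3)CC[C@]2(C)C1=O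
F6 | step 6 | 3α-hydroxy-4-methylene compound with C8 dioxolane and C1=C10 alkene | O[C@@H]1CC=C2CC3(OCCO3)CC[C@]2(C)C1=C
F7 | step 6 | 3α-hydroxy-4β,5β-dimethyl compound with C8 dioxolane and C1=C10 alkene | O[C@@H]1CC=C2CC3(OCCO3)CC[C@]2(C)[C@H]1C
F8 | step 6 | (4aR,5R,6R)-6-hydroxy-4a,5-dimethyl-4,4a,5,6,7,8-hexahydronaphthalen-2(3H)-one (3α-hydroxy enone) | O[C@@H]1CCC2=CC(=O)CC[C@]2(C)[C@H]1C
F9 | step 11 | tertiary trimethylsilyl ether of 17 | CC(C)(C)[Si](C)(C)O[C@@H]1CCC2=CC(=O)[C@H](C(C)(C)O[Si](C)(C)C)C[C@]2(C)[C@H]1C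
F10 | step 11 | C7=C8 trimethylsilyl dienol ether of F9 | CC(C)(C)[Si](C)(C)O[C@@H]1CCC2=CC(O[Si](C)(C)C)=C(C(C)(C)O[Si](C)(C)C)C[C@]2(C)[C@H]1C
F11 | step 11 | 3-(TBSO)-11-(trimethylsilyloxy)eremophila-6,9-dien-8-one | CC(C)(C)[Si](C)(C)O[C@@H]1CCC2=CC(=O)C(C(C)(C)O[Si](C)(C)C)=C[C@]2(C)[C@H]1C
F12 | step 16 | (Z)-3-iodo-2-methylprop-2-enoyl chloride | I/C=C(/C)C(Cl)=O
F13 | step 16 | C3 (Z)-3-iodo-2-methylprop-2-enoate of 22 | I/C=C(/C)C(=O)O[C@@H]1CCC2=CC(=O)C(C(C)(C)O)=C[C@]2(C)[C@H]1C
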